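**Retrosynthetic overview**
- Ring C (2H-pyran) is opened first by retro-oxa-6π. This gives the dimer-level vinyl o-quinone methide, the species that dehydrogenation of a prenyl side chain is presumed to give in the plant. A retro-Knoevenagel step then removes the C5 unit as prenal.
- The chromene-free dimer is cut at the CH2 bridge (retro-Michael) into phloroacetophenone and the 6-methylene trione of acetylfilicinic acid. The CH2 comes from an iminium salt.
- Acetylfilicinic acid goes back to phloroacetophenone by retro gem-dimethylation, the dearomative counterpart of the two SAM methylations.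
- Ring order: rings A (filicinic) and B (aromatic) are both bought as the same aromatic polyketide. Ring A is reshaped first and the bridge follows. Ring C is the only ring closed, and it is closed last on the unprotected dimer, where a single aromatic CH is left.

Assumption: the target has no stereocentre and no stereogenic double bond, so it is achiral and no enantiomer has to be selected. All β-triketone units are drawn in the enol tautomer of the given SMILES.

**Step 1**
Reactants: 1 2,4,6-trihydroxyacetophenone (phloroacetophenone); 2 iodomethane
Product: 3 acetylfilicinic acid (2-acetyl-3,5-dihydroxy-4,4-dimethylcyclohexa-2,5-dien-1-one)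
Conditions: NaOMe (3.0 equiv), MeI (2.1 equiv), MeOH, 0 °C to rt, 16 h; then 1 M HCl
Reagents that add atoms: iodomethane 2, CI
Why: Dearomative double C-alkylation of a phloroglucinolate: in MeOH the solvated anion reacts at carbon, the carbon that already carries one methyl is the most nucleophilic site, and after the second methylation the product rests as a delocalised, poorly nucleophilic β-triketone anion, so about two equivalents of MeI stop the reaction mainly at 3; no stereocentre is formed.

**Step 2**
Reactants: 3 acetylfilicinic acid; 4 N,N-dimethylmethyleneiminium iodide (Eschenmoser's salt); 1 2,4,6-trihydroxyacetophenone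
Product: 7 2-acetyl-6-[(3-acetyl-2,4,6-trihydroxyphenyl)methyl]-3,5-dihydroxy-4,4-dimethylcyclohexa-2,5-dien-1-one, via Mannich base 5 (not isolated), via methylene trione 6 (not isolated)
Conditions: 4 (1.0 equiv), MeCN, 0 °C to rt, 1 h; then 1 (3.0 equiv), NaOAc (1.1 equiv), 50 °C, 3 h; then 1 M HCl
Reagents that add atoms: N,N-dimethylmethyleneiminium iodide 4, C[N+](C)=C.[I-]
Why: Mannich reaction, E1cB retro-Mannich elimination and Michael (Friedel–Crafts type) addition in one flask: the one-carbon unit is fixed on the only free enol carbon of 3 before any phenol is present, which excludes the symmetrical bis-filicinic dimer, 5 then sheds Me2NH to the strongly electrophilic enetrione 6 (a quinone methide equivalent), and a threefold excess of cheap, recoverable 1 holds back a second alkylation; no stereocentre is formed.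

**Step 3**
Reactants: 7 chromene-free methylene-bridged dimer; 8 3-methylbut-2-enal (prenal)
Product: 10 2-acetyl-6-[(8-acetyl-5,7-dihydroxy-2,2-dimethyl-2H-chromen-6-yl)methyl]-3,5-dihydroxy-4,4-dimethylcyclohexa-2,5-dien-1-one, via vinyl o-quinone methide 9 (not isolated)
Conditions: 8 (1.5 equiv), piperidinium acetate (20 mol %), THF, 60 °C, 8 h
Reagents that add atoms: 3-methylbut-2-enal 8, CC(C)=CC=O
Why: Knoevenagel condensation followed by oxa-6π electrocyclisation (formal [3+3] chromene annulation): the iminium ion of 8 attacks the single free aromatic CH of 7 (ring A has no free enol carbon), loss of piperidine gives 9, the dienone that oxidation of a prenylated dimer would give, so prenylation and dehydrogenation merge into one operation, and 9 closes onto the carbonyl oxygen next to the acetyl-bearing carbon, the mode usually preferred by 3-alkylated acylphloroglucinols (the other closure is removed by chromatography), while a secondary amine salt is chosen because a primary amine would be captured as a stable enaminone by the 2-acetyl-1,3-dione of ring A; no stereocentre is formed because C2 of the pyran carries two methyl groups.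

**Compound list**
1 | 2,4,6-trihydroxyacetophenone (phloroacetophenone) | CC(=O)c1c(O)cc(O)cc1O | starting material
2 | iodomethane | CI | starting material
3 | acetylfilicinic acid, 2-acetyl-3,5-dihydroxy-4,4-dimethylcyclohexa-2,5-dien-1-one | CC(=O)C1=C(O)C(C)(C)C(O)=CC1=O | intermediate
4 | N,N-dimethylmethyleneiminium iodide (Eschenmoser's salt) | C[N+](C)=C.[I-] | starting material
5 | Mannich base, 2-acetyl-6-[(dimethylamino)methyl]-3,5-dihydroxy-4,4-dimethylcyclohexa-2,5-dien-1-one (formed as its hydroiodide, not isolated) | CC(=O)C1=C(O)C(C)(C)C(O)=C(CN(C)C)C1=O | intermediate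
6 | methylene trione, 2-acetyl-3-hydroxy-4,4-dimethyl-6-methylidenecyclohex-2-ene-1,5-dione (not isolated) | CC(=O)C1=C(O)C(C)(C)C(=O)C(=C)C1=O | intermediate
7 | 2-acetyl-6-[(3-acetyl-2,4,6-trihydroxyphenyl)methyl]-3,5-dihydroxy-4,4-dimethylcyclohexa-2,5-dien-1-one | CC(=O)C1=C(O)C(C)(C)C(O)=C(Cc2c(O)cc(O)c(C(C)=O)c2O)C1=O | intermediate
8 | 3-methylbut-2-enal (prenal) | CC(C)=CC=O | starting material
9 | vinyl o-quinone methide, 2-acetyl-6-{[(3Z)-5-acetyl-2,6-dihydroxy-3-(3-methylbut-2-en-1-ylidene)-4-oxocyclohexa-1,5-dien-1-yl]methyl}-3,5-dihydroxy-4,4-dimethylcyclohexa-2,5-dien-1-one (not isolated) | CC(=O)C1=C(O)C(C)(C)C(O)=C(CC2=C(O)/C(=C/C=C(C)C)C(=O)C(C(C)=O)=C2O)C1=O | intermediate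
10 | 2-acetyl-6-[(8-acetyl-5,7-dihydroxy-2,2-dimethyl-2H-chromen-6-yl)methyl]-3,5-dihydroxy-4,4-dimethylcyclohexa-2,5-dien-1-one (achiral) | CC(=O)C1=C(O)C(C)(C)C(O)=C(Cc2c(O)c3c(c(C(C)=O)c2O)OC(C)(C)C=C3)C1=O | target

**Total step count:** 3. **Longest linear sequence:** 3 (1 → 3 → 7 → 10).

**Steps most likely to fail**

Step 3 carries the highest risk.
- The warm amine salt can reopen the CH2 bridge (retro-Michael) and scramble 7 into symmetrical dimers.
- 9 can also close onto the oxygen next to the bridge.

The fallback sets out from 1 and comes back to the route at 9. The C5 unit is brought in at the prenyl oxidation level and oxidised afterwards. 1 is C-alkylated with prenyl bromide (1-bromo-3-methylbut-2-ene; KOH, H2O, 0 °C) to 1-[2,4,6-trihydroxy-3-(3-methylbut-2-en-1-yl)phenyl]ethanone F1, which has a single free ring carbon. One equivalent of it takes the place of 1 as the trap for 6, made from 3 and 4 as in step 2. This gives the prenylated dimer 2-acetyl-6-{[3-acetyl-2,4,6-trihydroxy-5-(3-methylbut-2-en-1-yl)phenyl]methyl}-3,5-dihydroxy-4,4-dimethylcyclohexa-2,5-dien-1-one F2. 2,3-Dichloro-5,6-dicyano-1,4-benzoquinone (DDQ, 1.05 equiv, toluene, rt) then removes hydride from the benzylic and allylic CH2 of the side chain. Loss of a phenol proton gives 9 at room temperature with no amine present, so the bridge is not stressed, and 9 closes to 10 as before. This costs one more step.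

Step 2 is the next most at risk.
- 7 can be alkylated a second time by 6, giving a trimer.
- 6 can dimerise with itself.

The fallback sets out from 1 and 4 and comes back at 7. The roles of the two halves are exchanged. 1 (2 equiv) reacts with 4 (1 equiv; MeCN, NaOAc, rt) to give 1-{3-[(dimethylamino)methyl]-2,4,6-trihydroxyphenyl}ethanone F3. This is freed from excess 1 and from bis-adduct by acid–base extraction. Heating it with 3 (1.5 equiv) in 1,4-dioxane at 90 °C expels dimethylamine to give the aromatic o-quinone methide 2-acetyl-3,5-dihydroxy-6-methylidenecyclohexa-2,4-dien-1-one F4. The free enol carbon of 3 captures this at once to give 7. Each aromatic ring carries exactly one CH2 before it meets 3, so the statistical problem is settled at the cheapest stage.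

Step 1 is the third risk.
- Methylation gives a statistical mixture of mono-, gem-di-, tri- and tetramethyl products, and stopping at 3 may be inefficient.

The fallback sets out from 1 and 2 and comes back at 6. Methylation is pushed one stage further (MeI 3.3 equiv, NaOMe 4 equiv, MeOH) to 2-acetyl-3,5-dihydroxy-4,4,6-trimethylcyclohexa-2,5-dien-1-one F5, which is also the main over-methylation product of step 1. The bridge carbon then arrives as the third methyl group. Ag2O and TEMPO (2,2,6,6-tetramethylpiperidin-1-oxyl) in THF at rt dehydrogenate the C6 methyl enol directly to 6 in the presence of 1 (3 equiv), which traps it as 7. Compounds 3, 4 and 5 are then not needed.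

**Further compounds**
F1 | step 3 | 1-[2,4,6-trihydroxy-3-(3-methylbut-2-en-1-yl)phenyl]ethanone | CC(=O)c1c(O)cc(O)c(CC=C(C)C)c1O
F2 | step 3 | 2-acetyl-6-{[3-acetyl-2,4,6-trihydroxy-5-(3-methylbut-2-en-1-yl)phenyl]methyl}-3,5-dihydroxy-4,4-dimethylcyclohexa-2,5-dien-1-one | CC(=O)C1=C(O)C(C)(C)C(O)=C(Cc2c(O)c(CC=C(C)C)c(O)c(C(C)=O)c2O)C1=O
F3 | step 2 | 1-{3-[(dimethylamino)methyl]-2,4,6-trihydroxyphenyl}ethanone | CC(=O)c1c(O)cc(O)c(CN(C)C)c1O
F4 | step 2 | 2-acetyl-3,5-dihydroxy-6-methylidenecyclohexa-2,4-dien-1-one | CC(=O)C1=C(O)C=C(O)C(=C)C1=O
F5 | step 1 | 2-acetyl-3,5-dihydroxy-4,4,6-trimethylcyclohexa-2,5-dien-1-one | CC(=O)C1=C(O)C(C)(C)C(O)=C(C)C1=O
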